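**Convention.** Coumarin numbering (O1, C2 … C8a) is used for these atoms in every precursor. Primed numbers refer to ring B.

## The problem

1. The target joins three C6–C3 units. These are a 6,7-dihydroxycoumarin (benzo ring A; pyranone ring P made of O1, C2, C3, C4, C4a, C8a), a caffeoyl unit (ring B, C1'–C6', side chain C7'=C8'–C9') and (R)-3-(3,4-dihydroxyphenyl)lactic acid (ring C, carbinol carbon Cα).
2. Rings P and B are joined by the bond C3–O4'. This is an enol aryl ether at the α-carbon of an unsaturated lactone, a position no nucleophile reaches by addition–elimination, and no simple building block offers this connectivity.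
3. The ether must sit on O4' alone while O3', its ortho neighbour on ring B, stays a free phenol, so the two oxygens of one catechol have to be told apart.
4. Cα is the only stereocenter, and nothing else in the molecule can control it. It must come from a small fragment, and as an acyloxy-bearing α-carbon of an acid it can be epimerized by base.
5. Five phenols (two of them in catechols that oxidise in basic, aerated media), a free acid, an alkyl ester and a lactone forbid hydroxide. The alkenes C7'=C8' and C3=C4 forbid hydrogenolysis, so few masking groups qualify.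
6. The feature that opens the plan is that O3'–H stands ortho to O4'. The six atoms O3', C3', C4', O4', C3 and C2 can therefore form a ring of their own, and the carbonyl C2 can be bound to O3' (a 1,4-benzodioxin-2-one on ring B) as well as to O1 (ring P).
7. Seen this way, the free hydroxyl is not a group to protect but the leaving group of an acyl transfer. Ring P is one acyl shift and one aldol dehydration away from the small lactone 5 and the salicylaldehyde 7.

## Retrosynthesis

**20 ⇒ 19 (O–C bonds of three masking groups).**
- Bonds cut: the tert-butyl ester on the carboxyl, the isopropylidene ketal on ring C and the diphenylmethylene ketal on ring A.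
- Against the neighbours: benzyl ethers would need hydrogenolysis, which also saturates C7'=C8' and C3=C4. Methyl ethers need boron halides next to an ester. Acyl groups need base next to Cα and next to catechols.
- Gain: all three chosen groups leave with acid alone, and O3' needs no group at all. Compound 19 has the same skeleton but is not oxidisable and can be purified.
- Demand on the forward step: one acidolysis that leaves the ester, lactone, enol ether, alkenes and Cα untouched.

**19 ⇒ 10 + 18 (C7'=C8').**
- Against the acyl bond C9'–O: esterifying a cinnamic acid with 16 would force protection of O3' and bring a basic acylation catalyst next to Cα.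
- Against C1'–C7': this cut would need a halogen on ring B, which removes the para acceptor that distinguishes O4' from O3'.
- Gain: cutting the alkene lets ring B arrive as an aldehyde, the very group that makes O4' acidic at the start. The 47-carbon compound 19 falls into pieces of 29 and 19 carbons.
- Demand: an E-selective decarboxylative condensation that tolerates a free phenol.

**10 ⇒ 5 + 7 (key: C3=C4 and O1–C2 cut, C2 re-tied to O3').**
- Against the neighbours: cutting C3–O4' leaves an sp2 α-carbon that resists substitution. Cutting the two bonds from ring A to ring P replaces a cheap aldehyde by a costly aryne precursor. Cutting the same two bonds from an open, protected acid needs a protecting group for O3', an activator for C2 and a dehydrating agent.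
- Gain: the dioxinone ring of 5 does all three jobs and also stores the O4'/O3' decision. Compound 10 has a tetracyclic core and 29 carbons. Compound 5 is a nine-carbon bicycle made in two steps, and 7 is made in one.
- Demand: acyl transfer from O3' to the phenoxide of 7, and an intramolecular aldol at the formyl group of ring A only. Dehydration serves as the irreversible exit.

**5 ⇒ 3 ⇒ 1 + 2 (O3'–C2, then O4'–C3).**
- The lactone bond is an ordinary dehydration of acid 4.
- The ether bond is made at an sp3 carbon, where C–O formation is easy, rather than at the finished enol ether.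
- The para formyl group of 1 makes the 4-OH the more acidic phenol, so a weak base should select O4'.
- Atoms C2 and C3 of the coumarin are bought in 2.

**7 ⇒ 6 (two O–C bonds of the ketal).**
- Only the oxygens at C4 and C5 of 6 are vicinal and can be bridged. The 2-OH, which becomes O1, is left free by geometry and not by reagent control.
- A bridging ketal is preferred to two separate ethers for this reason.

**18 ⇒ 16 + 17 (O–C9').**
- The acyl bond to the oxygen on Cα is made early, on a small molecule, by neutral thermal opening of 17.
- The C–O bond at Cα is not touched, so the configuration is retained.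
- Compound 17 supplies C8' and C9'.

**16 ⇒ 15 ⇒ 14 ⇒ 11 + 12 (aryl–CH2 bond, ester exchange).**
- Cutting the bond between ring C and its benzylic carbon leads to an aryl nucleophile from 11 and to the epoxide 12, which carries Cα in the right configuration.
- Creating Cα by reduction of an arylpyruvate would cost more steps and a stoichiometric chiral reagent.
- The methyl ester of 12 cannot be removed at the end beside the cinnamate, so it is exchanged for the acid-labile tert-butyl ester on the small fragment.

## Roads not taken

**Alternative 1: the first-draw route.**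
- Cut: C3=C4 and O1–C2 from an open, fully protected acid, then the ester bond C9'–O as the last union.
- Forward: O3' is capped to give acid A1. A Perkin–Oglialoro condensation of A1 with 7 in a hot carboxylic anhydride and amine gives coumarin A2. Chain extension gives cinnamic acid A3, which is esterified with 16 by a carbodiimide and then deprotected.
- Why the chosen plan is better: Alternative 1 uses three separate devices (cap on O3', activator for C2, water scavenger) for what the ring of 5 does alone. It runs above 100 °C and adds a protection step and a separate esterification. That last union also places a nucleophilic acylation catalyst beside Cα.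

**Alternative 2: cut C3–O4' on the finished coumarin.**
- Forward, metal route: CuI-catalysed Ullmann-type etherification of bromide A4 with a ring-B phenol.
- Forward, metal-free relay with free catechol 1: O3' adds to C4, O4' displaces bromide at the now sp3 C3 to give tetracycle A5, and a retro-Michael step frees O3' to give 10.
- Why the chosen plan is better:
  - C3 is the α-carbon of the enoate, so there is no direct addition–elimination.
  - Hot phenoxide opens the lactone, and 3-halocoumarins then contract to benzofuran-2-carboxylates (Perkin rearrangement).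
  - A free catechol binds copper, so O3' would need a protecting group.
  - In the relay, the O4'/O3' choice rests on a Curtin–Hammett balance of two phenoxides instead of a bond already in place.
  - The donor-rich ring A makes C4 a poor acceptor.
  - A4 costs as many steps as 5, so nothing is gained.

**Alternative 3: cut C4a–C4 and C8a–O1 at once (aryne).**
- Forward: fluoride releases the symmetric aryne A7 from silyl triflate A6. A [2+2] addition to the C=O of a formamide followed by ring opening gives the aminomethylene quinone methide A8, which is trapped by the enolate of 5 to give 10.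
- Merit: two bonds to ring A form in one operation, and the symmetry of A7 removes any question of orientation.
- Why the chosen plan is better: A6 needs about four steps (halogenation, silylation, silyl shift, triflation) to replace aldehyde 7, which needs one. The phenoxide O3' and the amine set free would both add to A7, and fluoride endangers lactone 5. The run-up would consume what the step gains.

Key step: step 4

Assumption: compounds 1, 2, 6, 11, 12 (enantiopure R) and 17 are taken as catalogue chemicals. All steps that involve free catechols or phenoxides are run under argon.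

## Route

Step 1
Reactants: 1 3,4-dihydroxybenzaldehyde; 2 tert-butyl bromoacetate
Product: 3 tert-butyl 2-(4-formyl-2-hydroxyphenoxy)acetate
Conditions: NaHCO3 (1.5 equiv), DMF, 40 °C
Reagents that add atoms: none
Why: Williamson ether synthesis under weak-base control: only the 4-OH, para to the formyl group and therefore the more acidic phenol, is deprotonated by NaHCO3, so O4' should be alkylated and O3' left free. Selective 4-O-alkylation of this aldehyde with hydrogencarbonate in DMF is a known reaction type.

Step 2
Reactants: 3 tert-butyl 2-(4-formyl-2-hydroxyphenoxy)acetate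
Product: 5 3-oxo-2,3-dihydro-1,4-benzodioxine-6-carbaldehyde (carbonyl C2 on O3', methylene C3 on O4', formyl para to O4'), via hydroxy acid 4 (not isolated)
Conditions: p-TsOH·H2O (0.1 equiv), toluene, reflux, Dean–Stark trap
Reagents that add atoms: none
Why: Acid-catalysed loss of isobutene from the tert-butyl ester gives 4, which should close by azeotropic lactonization onto the neighbouring phenol O3' (6-exo-trig). The aldehyde and the aryl ether are inert to these conditions.

Step 3
Reactants: 6 2,4,5-trihydroxybenzaldehyde
Product: 7 6-hydroxy-2,2-diphenyl-1,3-benzodioxole-5-carbaldehyde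
Conditions: Ph2CCl2 (1.1 equiv), K2CO3 (2.5 equiv), MeCN, 23 → 60 °C
Reagents that add atoms: dichlorodiphenylmethane, ClC(Cl)(c1ccccc1)c1ccccc1
Why: Catechol ketalization by double O-alkylation with a gem-dichloride: only the vicinal 4- and 5-oxygens can be bridged in a five-membered ring. The 2-OH is held by a hydrogen bond to the formyl oxygen, and any ether formed there should fall apart on aqueous work-up.

Step 4
Reactants: 5 3-oxo-2,3-dihydro-1,4-benzodioxine-6-carbaldehyde; 7 6-hydroxy-2,2-diphenyl-1,3-benzodioxole-5-carbaldehyde
Product: 10 3-hydroxy-4-[(6-oxo-2,2-diphenyl-6H-[1,3]dioxolo[4,5-g]chromen-7-yl)oxy]benzaldehyde, via open aryl ester 8 (not isolated), via aldol lactone 9 (not isolated)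
Conditions: DBU (0.5 equiv), 4 Å molecular sieves, MeCN, 23 → 50 °C
Reagents that add atoms: none
Why: Proposed new method: a lactone-to-lactone ring switch, argued from the mechanism as follows. DBU makes the phenoxide of 7, which adds to the aryl-ester carbonyl C2 of 5 and expels O3' of ring B (reversible addition–elimination), so the dioxinone ring opens to 8 and the free ring-B hydroxyl of the target appears. In 8 the methylene C3 lies between an aryloxy group and the ester of an electron-poor phenol; its enolate attacks the ortho formyl carbon C4 in a 6-(enolendo)-exo-trig aldol closure of ring P to give 9, and E1cB dehydration of 9 gives the conjugated coumarin 10, the irreversible step that drains all earlier equilibria. The closest known reaction types are the base-induced cyclization of 2-formylaryl aryloxyacetates to 3-aryloxycoumarins (second half of the Perkin–Oglialoro synthesis) and the condensation of benzofuran-2(3H)-ones with salicylaldehydes to 3-(2-hydroxyaryl)coumarins, in which a phenolic lactone likewise hands its acyl group to the salicyl oxygen. The two stereocenters of 9 (C3, C4) are transient and vanish on dehydration, so no stereocontrol is needed. The site question (C3 on O4', O3' free) is not decided here but is built into the ring of 5. The step needs chemoselectivity between two formyl groups: only that of ring A stands ortho to the acylated oxygen and reaches C3 through a six-membered transition state, whereas that of ring B, para to O4', could react only between molecules and only with the less acidic lactone 5. The sieves take up the water, which would otherwise hydrolyse 5.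

Step 5
Reactants: 11 5-bromo-2,2-dimethyl-1,3-benzodioxole; 12 methyl (2R)-oxirane-2-carboxylate
Product: 14 methyl (2R)-3-(2,2-dimethyl-1,3-benzodioxol-5-yl)-2-hydroxypropanoate, via arylmagnesium bromide 13 (not isolated)
Conditions: Mg turnings, THF, 40 °C; CuI (0.1 equiv), −40 °C; then 12, −40 → −20 °C; water quench
Reagents that add atoms: magnesium, [Mg] (kept in 13, lost on work-up)
Why: Copper-catalysed SN2 opening of a terminal epoxide by an aryl Grignard reagent at the unsubstituted carbon. No bond to the stereocenter is touched and the priority order is unchanged, so the (R) configuration of 12 becomes the (R) configuration of 14. At low temperature the organocopper species should attack the epoxide faster than the ester.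

Step 6
Reactants: 14 methyl (2R)-3-(2,2-dimethyl-1,3-benzodioxol-5-yl)-2-hydroxypropanoate
Product: 15 (2R)-3-(2,2-dimethyl-1,3-benzodioxol-5-yl)-2-hydroxypropanoic acid
Conditions: LiOH (1.5 equiv), THF/H2O, 0 °C; then cold 1 M HCl to pH 3
Reagents that add atoms: lithium hydroxide, [Li+].[OH-]
Why: Saponification of an α-hydroxy methyl ester at 0 °C, which should not enolize Cα. The acetonide is stable to base and to short contact with cold dilute acid.

Step 7
Reactants: 15 (2R)-3-(2,2-dimethyl-1,3-benzodioxol-5-yl)-2-hydroxypropanoic acid
Product: 16 tert-butyl (2R)-3-(2,2-dimethyl-1,3-benzodioxol-5-yl)-2-hydroxypropanoate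
Conditions: tert-butyl 2,2,2-trichloroacetimidate (2 equiv), CH2Cl2/cyclohexane, 23 °C
Reagents that add atoms: tert-butyl 2,2,2-trichloroacetimidate, CC(C)(C)OC(=N)C(Cl)(Cl)Cl
Why: tert-Butylation of a carboxylic acid with the trichloroacetimidate, which the acid itself protonates. Without an added Lewis acid the secondary alcohol should not react, and Cα is not involved.

Step 8
Reactants: 16 tert-butyl (2R)-3-(2,2-dimethyl-1,3-benzodioxol-5-yl)-2-hydroxypropanoate; 17 Meldrum's acid (2,2-dimethyl-1,3-dioxane-4,6-dione)
Product: 18 3-{[(2R)-1-tert-butoxy-3-(2,2-dimethyl-1,3-benzodioxol-5-yl)-1-oxopropan-2-yl]oxy}-3-oxopropanoic acid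
Conditions: toluene, 105 °C
Reagents that add atoms: none
Why: Thermal alcoholysis of Meldrum's acid, a known route to malonic half-esters even from hindered alcohols, under neutral conditions. The O–Cα bond is not broken, so the configuration is retained.

Step 9
Reactants: 10 3-hydroxy-4-[(6-oxo-2,2-diphenyl-6H-[1,3]dioxolo[4,5-g]chromen-7-yl)oxy]benzaldehyde; 18 the malonic half-ester
Product: 19 tert-butyl (2R)-3-(2,2-dimethyl-1,3-benzodioxol-5-yl)-2-{[(2E)-3-{3-hydroxy-4-[(6-oxo-2,2-diphenyl-6H-[1,3]dioxolo[4,5-g]chromen-7-yl)oxy]phenyl}prop-2-enoyl]oxy}propanoate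
Conditions: 18 (1.3 equiv), pyridine, piperidine (0.1 equiv), 50 °C
Reagents that add atoms: none
Why: Knoevenagel–Doebner condensation of a malonic half-ester, whose decarboxylative elimination gives the E-cinnamate and which is known to tolerate free phenolic aldehydes. Ketals, tert-butyl ester and the donor-rich coumarin should be inert to the weak amine medium, and Cα is not touched.

Step 10
Reactants: 19 the protected ester
Product: 20 (2R)-3-(3,4-dihydroxyphenyl)-2-{[(2E)-3-{4-[(6,7-dihydroxy-2-oxo-2H-chromen-3-yl)oxy]-3-hydroxyphenyl}prop-2-enoyl]oxy}propanoic acid (target)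
Conditions: TFA/CH2Cl2/H2O (10:10:1), 0 → 23 °C, argon
Reagents that add atoms: none
Why: Global acidolysis: the tert-butyl ester loses isobutene, and both ketals hydrolyse through stabilised oxocarbenium ions. The alkyl ester, the lactone, the carbonyl-deactivated enol ether, both alkenes and Cα are not attacked by acid at room temperature.

## Compound list

1 | 3,4-dihydroxybenzaldehyde | O=Cc1ccc(O)c(O)c1 | starting material
2 | tert-butyl bromoacetate | CC(C)(C)OC(=O)CBr | starting material
3 | tert-butyl 2-(4-formyl-2-hydroxyphenoxy)acetate | O=Cc1ccc(OCC(=O)OC(C)(C)C)c(O)c1 | intermediate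
4 | 2-(4-formyl-2-hydroxyphenoxy)acetic acid | O=Cc1ccc(OCC(=O)O)c(O)c1 | intermediate
5 | 3-oxo-2,3-dihydro-1,4-benzodioxine-6-carbaldehyde | O=Cc1ccc2OCC(=O)Oc2c1 | intermediate
6 | 2,4,5-trihydroxybenzaldehyde | O=Cc1cc(O)c(O)cc1O | starting material
7 | 6-hydroxy-2,2-diphenyl-1,3-benzodioxole-5-carbaldehyde | O=Cc1cc2OC(c3ccccc3)(c3ccccc3)Oc2cc1O | intermediate
8 | 6-formyl-2,2-diphenyl-1,3-benzodioxol-5-yl 2-(4-formyl-2-hydroxyphenoxy)acetate | O=Cc1ccc(OCC(=O)Oc2cc3OC(c4ccccc4)(c4ccccc4)Oc3cc2C=O)c(O)c1 | intermediate
9 | 3-hydroxy-4-[(8-hydroxy-6-oxo-2,2-diphenyl-7,8-dihydro-6H-[1,3]dioxolo[4,5-g]chromen-7-yl)oxy]benzaldehyde (transient, diastereomers not defined) | O=Cc1ccc(OC2C(O)c3cc4OC(c5ccccc5)(c5ccccc5)Oc4cc3OC2=O)c(O)c1 | intermediate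
10 | 3-hydroxy-4-[(6-oxo-2,2-diphenyl-6H-[1,3]dioxolo[4,5-g]chromen-7-yl)oxy]benzaldehyde | O=Cc1ccc(Oc2cc3cc4OC(c5ccccc5)(c5ccccc5)Oc4cc3oc2=O)c(O)c1 | intermediate
11 | 5-bromo-2,2-dimethyl-1,3-benzodioxole | CC1(C)Oc2ccc(Br)cc2O1 | starting material
12 | methyl (2R)-oxirane-2-carboxylate | COC(=O)[C@H]1CO1 | starting material
13 | (2,2-dimethyl-1,3-benzodioxol-5-yl)magnesium bromide | CC1(C)Oc2ccc([Mg]Br)cc2O1 | intermediate
14 | methyl (2R)-3-(2,2-dimethyl-1,3-benzodioxol-5-yl)-2-hydroxypropanoate | O[C@H](Cc1ccc2OC(C)(C)Oc2c1)C(=O)OC | intermediate
15 | (2R)-3-(2,2-dimethyl-1,3-benzodioxol-5-yl)-2-hydroxypropanoic acid | O[C@H](Cc1ccc2OC(C)(C)Oc2c1)C(=O)O | intermediate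
16 | tert-butyl (2R)-3-(2,2-dimethyl-1,3-benzodioxol-5-yl)-2-hydroxypropanoate | O[C@H](Cc1ccc2OC(C)(C)Oc2c1)C(=O)OC(C)(C)C | intermediate
17 | Meldrum's acid (2,2-dimethyl-1,3-dioxane-4,6-dione) | CC1(C)OC(=O)CC(=O)O1 | starting material
18 | 3-{[(2R)-1-tert-butoxy-3-(2,2-dimethyl-1,3-benzodioxol-5-yl)-1-oxopropan-2-yl]oxy}-3-oxopropanoic acid | OC(=O)CC(=O)O[C@H](Cc1ccc2OC(C)(C)Oc2c1)C(=O)OC(C)(C)C | intermediate
19 | tert-butyl (2R)-3-(2,2-dimethyl-1,3-benzodioxol-5-yl)-2-{[(2E)-3-{3-hydroxy-4-[(6-oxo-2,2-diphenyl-6H-[1,3]dioxolo[4,5-g]chromen-7-yl)oxy]phenyl}prop-2-enoyl]oxy}propanoate | O=C(/C=C/c1ccc(Oc2cc3cc4OC(c5ccccc5)(c5ccccc5)Oc4cc3oc2=O)c(O)c1)O[C@H](Cc1ccc2OC(C)(C)Oc2c1)C(=O)OC(C)(C)C | intermediate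
20 | (2R)-3-(3,4-dihydroxyphenyl)-2-{[(2E)-3-{4-[(6,7-dihydroxy-2-oxo-2H-chromen-3-yl)oxy]-3-hydroxyphenyl}prop-2-enoyl]oxy}propanoic acid | O=C(/C=C/c1ccc(Oc2cc3cc(O)c(O)cc3oc2=O)c(O)c1)O[C@H](Cc1ccc(O)c(O)c1)C(=O)O | target

## Count and risks

Total step count: 10. Longest linear sequence: 6 (steps 5, 6, 7, 8, 9, 10). The ring-B branch (steps 1, 2, 4, 9, 10) has 5 steps.

**Step 4 (key step, Proposed new method).**
- What may go wrong:
  - Intermolecular aldol condensation at the ring-B formyl group could lead to oligomers.
  - The water set free could hydrolyse lactone 5.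
  - The stationary share of 8 may be too small, because re-closure to 5 is intramolecular while its opening is not.
- Fallback (known chemistry): it sets out from 3 and 7 and comes back at 10.
  - Ester 3 is cleaved with TFA and acid 4 is isolated.
  - Acid 4 and aldehyde 7 are heated with acetic anhydride and triethylamine (Perkin–Oglialoro coumarin synthesis). The anhydride caps O3', activates C2 and takes up the water.
  - This should give 5-formyl-2-[(6-oxo-2,2-diphenyl-6H-[1,3]dioxolo[4,5-g]chromen-7-yl)oxy]phenyl acetate F1.
  - Methanolysis of the aryl acetate with catalytic K2CO3 at 0 °C gives 10.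

**Step 1.**
- What may go wrong: loss of site selectivity and double alkylation. The bromoacetate is a very reactive electrophile, and proton exchange with the product can make the O3' phenoxide available.
- Fallback: it sets out from 2 and comes back at 4.
  - Bromide 2 alkylates the only free phenol of vanillin F2 (K2CO3, DMF) to give tert-butyl 2-(4-formyl-2-methoxyphenoxy)acetate F3. The site of the ether is fixed by the purchased methyl ether.
  - BBr3 (CH2Cl2, −78 → 0 °C) removes the methyl ether and the tert-butyl ester to give 4, which is lactonized as in step 2.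

**Step 9.**
- What may go wrong: slow condensation of a poorly soluble aldehyde, attack of the secondary amine on the coumarin lactone, and partial epimerization at Cα by enolization in the warm amine medium.
- Fallback: it sets out from 16 and comes back at 19, and it trades the amine-catalysed condensation for a neutral Wittig olefination.
  - Bromoacetyl bromide and pyridine give tert-butyl (2R)-2-[(bromoacetyl)oxy]-3-(2,2-dimethyl-1,3-benzodioxol-5-yl)propanoate F4.
  - PPh3 gives (2-{[(2R)-1-tert-butoxy-3-(2,2-dimethyl-1,3-benzodioxol-5-yl)-1-oxopropan-2-yl]oxy}-2-oxoethyl)(triphenyl)phosphonium bromide F5.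
  - A wash with aqueous Na2CO3 gives the stabilised ylide tert-butyl (2R)-3-(2,2-dimethyl-1,3-benzodioxol-5-yl)-2-{[(triphenylphosphoranylidene)acetyl]oxy}propanoate F6.
  - Ylide F6 should react with 10 in toluene at 23–60 °C to give the E-alkene 19 without any added base.

**Step 10.**
- What may go wrong: Friedel–Crafts tert-butylation of the electron-rich catechol rings by the tert-butyl cation. Cleavage of the ketal on the electron-poor ring A may also be slow, which lengthens the acid exposure of the ester.
- Fallback: it sets out from 10 and comes back at 20, and it moves the harder unmasking to a stage without ester or stereocenter.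
  - Compound 10 is heated in aqueous acetic acid to give 4-[(6,7-dihydroxy-2-oxo-2H-chromen-3-yl)oxy]-3-hydroxybenzaldehyde F7.
  - The Knoevenagel–Doebner condensation of F7 with 18, which tolerates free catechols under argon, gives tert-butyl (2R)-2-{[(2E)-3-{4-[(6,7-dihydroxy-2-oxo-2H-chromen-3-yl)oxy]-3-hydroxyphenyl}prop-2-enoyl]oxy}-3-(2,2-dimethyl-1,3-benzodioxol-5-yl)propanoate F8.
  - A short treatment of F8 with TFA/H2O gives 20.

## Further compounds

F1 | step 4 | 5-formyl-2-[(6-oxo-2,2-diphenyl-6H-[1,3]dioxolo[4,5-g]chromen-7-yl)oxy]phenyl acetate | CC(=O)Oc1cc(C=O)ccc1Oc1cc2cc3OC(c4ccccc4)(c4ccccc4)Oc3cc2oc1=O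
F2 | step 1 | vanillin (bought) | COc1cc(C=O)ccc1O
F3 | step 1 | tert-butyl 2-(4-formyl-2-methoxyphenoxy)acetate | COc1cc(C=O)ccc1OCC(=O)OC(C)(C)C
F4 | step 9 | tert-butyl (2R)-2-[(bromoacetyl)oxy]-3-(2,2-dimethyl-1,3-benzodioxol-5-yl)propanoate | BrCC(=O)O[C@H](Cc1ccc2OC(C)(C)Oc2c1)C(=O)OC(C)(C)C
F5 | step 9 | (2-{[(2R)-1-tert-butoxy-3-(2,2-dimethyl-1,3-benzodioxol-5-yl)-1-oxopropan-2-yl]oxy}-2-oxoethyl)(triphenyl)phosphonium bromide | [Br-].O=C(C[P+](c1ccccc1)(c1ccccc1)c1ccccc1)O[C@H](Cc1ccc2OC(C)(C)Oc2c1)C(=O)OC(C)(C)C
F6 | step 9 | tert-butyl (2R)-3-(2,2-dimethyl-1,3-benzodioxol-5-yl)-2-{[(triphenylphosphoranylidene)acetyl]oxy}propanoate | O=C(C=P(c1ccccc1)(c1ccccc1)c1ccccc1)O[C@H](Cc1ccc2OC(C)(C)Oc2c1)C(=O)OC(C)(C)C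
F7 | step 10 | 4-[(6,7-dihydroxy-2-oxo-2H-chromen-3-yl)oxy]-3-hydroxybenzaldehyde | O=Cc1ccc(Oc2cc3cc(O)c(O)cc3oc2=O)c(O)c1
F8 | step 10 | tert-butyl (2R)-2-{[(2E)-3-{4-[(6,7-dihydroxy-2-oxo-2H-chromen-3-yl)oxy]-3-hydroxyphenyl}prop-2-enoyl]oxy}-3-(2,2-dimethyl-1,3-benzodioxol-5-yl)propanoate | O=C(/C=C/c1ccc(Oc2cc3cc(O)c(O)cc3oc2=O)c(O)c1)O[C@H](Cc1ccc2OC(C)(C)Oc2c1)C(=O)OC(C)(C)C
A1 | alternative 1 | 2-[4-formyl-2-(methoxymethoxy)phenoxy]acetic acid | COCOc1cc(C=O)ccc1OCC(=O)O
A2 | alternative 1 | 3-(methoxymethoxy)-4-[(6-oxo-2,2-diphenyl-6H-[1,3]dioxolo[4,5-g]chromen-7-yl)oxy]benzaldehyde | COCOc1cc(C=O)ccc1Oc1cc2cc3OC(c4ccccc4)(c4ccccc4)Oc3cc2oc1=O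
A3 | alternative 1 | (2E)-3-{3-(methoxymethoxy)-4-[(6-oxo-2,2-diphenyl-6H-[1,3]dioxolo[4,5-g]chromen-7-yl)oxy]phenyl}prop-2-enoic acid | COCOc1cc(/C=C/C(=O)O)ccc1Oc1cc2cc3OC(c4ccccc4)(c4ccccc4)Oc3cc2oc1=O
A4 | alternative 2 | 7-bromo-2,2-diphenyl-6H-[1,3]dioxolo[4,5-g]chromen-6-one | O=c1oc2cc3OC(c4ccccc4)(c4ccccc4)Oc3cc2cc1Br
A5 | alternative 2 | tetracyclic Michael–SN2 adduct of 1 and A4 (O3' on C4, O4' on C3, 3,4-dihydrocoumarin fused to a 1,4-benzodioxane, configuration not defined) | O=Cc1ccc2OC3C(Oc2c1)c1cc4OC(c5ccccc5)(c5ccccc5)Oc4cc1OC3=O
A6 | alternative 3 | 2,2-diphenyl-6-(trimethylsilyl)-1,3-benzodioxol-5-yl trifluoromethanesulfonate | C[Si](C)(C)c1cc2OC(c3ccccc3)(c3ccccc3)Oc2cc1OS(=O)(=O)C(F)(F)F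
A7 | alternative 3 | 5,6-didehydro-2,2-diphenyl-1,3-benzodioxole (aryne) | C1#CC=C2OC(c3ccccc3)(c3ccccc3)OC2=C1
A8 | alternative 3 | 6-[(dimethylamino)methylidene]-2,2-diphenyl-1,3-benzodioxol-5(6H)-one | CN(C)C=C1C=C2OC(c3ccccc3)(c3ccccc3)OC2=CC1=O
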